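**Overview**
1. The retrosynthesis first cuts the C3–O7' ether, the only link between the two coumarin bicycles. Both pieces are then the same monomer, scopoletin (7-hydroxy-6-methoxycoumarin).
2. Enabling feature: the 7-OH lies para to C4a, and C4a carries the C4=C3 bond of the pyranone ring. The spin of an O7 phenoxyl radical therefore extends to C3 (alpha to the C2 lactone carbonyl), and C3 of one radical can bond to O7 of another.
3. The monomer is cut at O1–C2 (lactone) and C3=C4 (olefination) to 2,4-dihydroxy-5-methoxybenzaldehyde and a C2 ylide. The aldehyde goes back to 2,4,5-trimethoxybenzaldehyde by two O–CH3 cleavages.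
4. Forward: the benzene ring is bought and the pyranone ring is closed on it in one pot (Wittig, E/Z isomerisation, lactonisation). Two finished bicycles are joined last by oxidative dehydrodimerisation, which closes no ring.
5. Stereochemistry: there is none to set. The cinnamate geometry disappears in the ring, and the transient sp3 C3 of the quinone methide is flattened on re-aromatisation.

Key step: step 3

Remark: the target has no stereocentre and no stereogenic double bond, so it is a single achiral compound and no asymmetric step is needed.

**Route**

Step 1
Reactants: 1 2,4,5-trimethoxybenzaldehyde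
Product: 2 2,4-dihydroxy-5-methoxybenzaldehyde
Conditions: AlCl3 (5 equiv.), CH2Cl2, 0 °C to rt; then ice, 2 M HCl
Reagents that add atoms: none
Why: Lewis-acid aryl methyl ether cleavage, in which AlCl3 bound to the formyl oxygen chelates the 2-methoxy group and makes the ortho and para methoxy oxygens oxocarbenium-like so that chloride removes their methyl groups, while the 5-methoxy group, meta to the aldehyde and without this activation, should stay, a selectivity well established for polymethoxybenzaldehydes.

Step 2
Reactants: 2 2,4-dihydroxy-5-methoxybenzaldehyde; 3 ethyl (triphenylphosphoranylidene)acetate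
Product: 6 scopoletin (7-hydroxy-6-methoxy-2H-chromen-2-one), via E-cinnamate 4 (not isolated), via Z-cinnamate 5 (not isolated)
Conditions: 3 (1.3 equiv.), PhNEt2, reflux (ca. 215 °C), N2; then 2 M HCl wash
Reagents that add atoms: 3 ethyl (triphenylphosphoranylidene)acetate, CCOC(=O)C=P(c1ccccc1)(c1ccccc1)c1ccccc1 (delivers C3, C2 and the carbonyl oxygen)
Why: Wittig olefination with a stabilised ylide tolerates the free phenols, and at the boiling point of diethylaniline the E-cinnamate 4 equilibrates with the Z isomer 5, which is drained irreversibly by attack of its 2-OH on the ester (intramolecular transesterification), the standard one-pot coumarin synthesis from salicylaldehydes.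

Step 3
Reactants: 6 scopoletin (two molecules)
Product: 9 7-hydroxy-6-methoxy-3-[(6-methoxy-2-oxo-2H-chromen-7-yl)oxy]-2H-chromen-2-one (target), via phenoxyl radical 7 (not isolated), via quinone methide dimer 8 (not isolated)
Conditions: horseradish peroxidase (cat.), H2O2 (0.3 equiv., syringe pump over several hours), acetone/0.1 M phosphate buffer pH 6 (1:4), ca. 5 mM in 6, rt; stopped at partial conversion, unreacted 6 recovered and recycled
Reagents that add atoms: none
Why: Proposed new method: the two oxidised states of the peroxidase each take one electron and one proton from the 7-OH of 6, and the radical 7 holds its spin on O7, C6, C8, C4a and, relayed by the C4=C3 bond, on C3 next to the lactone carbonyl; union of C3 of one radical with O7 of a second gives the para-quinone methide 8, whose C3-H (alpha to C2=O and vinylogous to the C7 ketone) is lost to the buffer while O7 is reprotonated, which restores the aromatic coumarin of 9. The closest known reaction type is the peroxidase/H2O2 or Ag2O dehydrodimerisation of ferulate esters, whose 8-O-4 quinone methides end in the same way by loss of H8 to give enol aryl ethers, and 6 is itself a fast peroxidase substrate, but a preparative C3-O7' coupling of a hydroxycoumarin has not been shown. No ring is closed, only the intermolecular C3-O7' bond is made. No stereocentre survives: C3 of 8 arises racemic without any controlling element and becomes sp2 again in 9. The step needs regioselectivity for C3-O7' over C3-C3', C3-C8', C8-C8' and C8-O7' pairing, and here the substrate helps because bonds made at C6 (OMe-bearing) or C4a (quaternary) cannot re-aromatise and should revert, C8 is crowded between the oxygen-bearing carbons C7 and C8a, C3 is the open terminus of the spin system and identical partners rule out cross-coupling statistics, although C-C linked isomers must still be expected and removed by chromatography. It also needs chemoselectivity against re-oxidation of the phenol 9, which is addressed by a deficit of slowly added H2O2, a large standing excess of 6 and a mostly aqueous medium from which the poorly soluble dimer should separate.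

**Compound list**
1 | 2,4,5-trimethoxybenzaldehyde | COc1cc(OC)c(C=O)cc1OC | starting material
2 | 2,4-dihydroxy-5-methoxybenzaldehyde | COc1cc(C=O)c(O)cc1O | intermediate
3 | ethyl (triphenylphosphoranylidene)acetate | CCOC(=O)C=P(c1ccccc1)(c1ccccc1)c1ccccc1 | starting material
4 | ethyl (E)-3-(2,4-dihydroxy-5-methoxyphenyl)prop-2-enoate (E-cinnamate, not isolated) | CCOC(=O)/C=C/c1cc(OC)c(O)cc1O | intermediate
5 | ethyl (Z)-3-(2,4-dihydroxy-5-methoxyphenyl)prop-2-enoate (Z-cinnamate, not isolated) | CCOC(=O)/C=C\c1cc(OC)c(O)cc1O | intermediate
6 | scopoletin, 7-hydroxy-6-methoxy-2H-chromen-2-one | COc1cc2ccc(=O)oc2cc1O | intermediate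
7 | scopoletin 7-phenoxyl radical (not isolated) | COc1cc2ccc(=O)oc2cc1[O] | intermediate
8 | rac-6-methoxy-3-[(6-methoxy-2-oxo-2H-chromen-7-yl)oxy]-3H-chromene-2,7-dione (para-quinone methide dimer, not isolated) | COC1=CC2=CC(Oc3cc4oc(=O)ccc4cc3OC)C(=O)OC2=CC1=O | intermediate
9 | 7-hydroxy-6-methoxy-3-[(6-methoxy-2-oxo-2H-chromen-7-yl)oxy]-2H-chromen-2-one | COc1cc2cc(Oc3cc4oc(=O)ccc4cc3OC)c(=O)oc2cc1O | target

**Step count**
Total step count: 3. Longest linear sequence: 3 steps (1 to 2 to 6 to 9).

**Steps most likely to fail**

Step 3. The radical pairs may combine through carbon (C3 with C3', C3 with C8') instead of through C3 and O7'. The phenolic product may also be drawn back into the oxidation and grow into oligomers.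
- The fallback uses known chemistry and makes the ether before the second pyranone ring exists. It sets out from 6, takes 2 as the second building block and comes back to the route at 9.
- O-Alkylation of 6 with tert-butyl bromoacetate (K2CO3, DMF) should give tert-butyl 2-[(6-methoxy-2-oxo-2H-chromen-7-yl)oxy]acetate F1.
- TFA in CH2Cl2 then frees 2-[(6-methoxy-2-oxo-2H-chromen-7-yl)oxy]acetic acid F2.
- A Perkin-type condensation of F2 with aldehyde 2 (Ac2O, Et3N, 120 °C) is the standard entry to 3-aryloxycoumarins. It closes the second lactone around the O-CH2 carbon, which becomes C3, and acetylates the remaining phenol, giving 7-acetoxy-6-methoxy-3-[(6-methoxy-2-oxo-2H-chromen-7-yl)oxy]-2H-chromen-2-one F3.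
- Methanolysis of the aryl acetate (K2CO3, MeOH, 0 °C, then acid) should deliver 9.

Step 1. The cleavage may stall after the first, chelation-assisted demethylation. Regiocontrol between the neighbouring 4- and 5-methyl ethers may also be lost under the Lewis acid.
- The fallback reverses the order of events: the ring is built first and the 7-OH is unmasked last, by a different mechanism. It sets out from 1 and comes back at 6.
- One equivalent of BCl3 (CH2Cl2, -78 to 0 °C) removes only the methyl ether chelated to the aldehyde and should give 2-hydroxy-4,5-dimethoxybenzaldehyde F4.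
- The one-pot Wittig-lactonisation with 3 in refluxing PhNEt2 passes through ethyl (E)-3-(2-hydroxy-4,5-dimethoxyphenyl)prop-2-enoate F5 and ethyl (Z)-3-(2-hydroxy-4,5-dimethoxyphenyl)prop-2-enoate F6, neither isolated. It ends at scoparone (6,7-dimethoxy-2H-chromen-2-one) F7.
- Nucleophilic dealkylation with LiCl in refluxing DMF is an SN2 attack of chloride on methyl that selects the ether with the better phenoxide leaving group. It should take the 7-methyl group, whose oxygen is conjugated with the lactone carbonyl through C4a and C4=C3, and give 6 after acidification.

Step 2. The acidic 4-OH may protonate and hold back the ylide, the E to Z isomerisation may be slow, and the electron-rich phenol may decompose at 215 °C.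
- The fallback replaces olefination by condensation with an activated methylene compound at low temperature. It sets out from 2 and comes back at 6.
- Knoevenagel condensation of 2 with Meldrum's acid (cat. piperidinium acetate, EtOH, reflux) is followed in the same pot by attack of the 2-OH on the dioxanedione. It should give 7-hydroxy-6-methoxy-2-oxo-2H-chromene-3-carboxylic acid F8.
- Protodecarboxylation (Cu powder, quinoline, 200 °C) then gives 6.

**Further compounds**
F1 | step 3 | tert-butyl 2-[(6-methoxy-2-oxo-2H-chromen-7-yl)oxy]acetate | COc1cc2ccc(=O)oc2cc1OCC(=O)OC(C)(C)C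
F2 | step 3 | 2-[(6-methoxy-2-oxo-2H-chromen-7-yl)oxy]acetic acid | COc1cc2ccc(=O)oc2cc1OCC(=O)O
F3 | step 3 | 7-acetoxy-6-methoxy-3-[(6-methoxy-2-oxo-2H-chromen-7-yl)oxy]-2H-chromen-2-one | COc1cc2cc(Oc3cc4oc(=O)ccc4cc3OC)c(=O)oc2cc1OC(C)=O
F4 | step 1 | 2-hydroxy-4,5-dimethoxybenzaldehyde | COc1cc(O)c(C=O)cc1OC
F5 | step 1 | ethyl (E)-3-(2-hydroxy-4,5-dimethoxyphenyl)prop-2-enoate | CCOC(=O)/C=C/c1cc(OC)c(OC)cc1O
F6 | step 1 | ethyl (Z)-3-(2-hydroxy-4,5-dimethoxyphenyl)prop-2-enoate | CCOC(=O)/C=C\c1cc(OC)c(OC)cc1O
F7 | step 1 | scoparone (6,7-dimethoxy-2H-chromen-2-one) | COc1cc2ccc(=O)oc2cc1OC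
F8 | step 2 | 7-hydroxy-6-methoxy-2-oxo-2H-chromene-3-carboxylic acid | COc1cc2cc(C(=O)O)c(=O)oc2cc1O
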